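**Retrosynthetic overview**

1. Target 21 consists of unit A, the (3R,4S) 4-aryloxy isochromanone, and unit B, the (3R,4R) 4-hydroxy isochromanone. It is cut at the ether C4(A)–O–C6(B) and, in each unit, at the aryl–carbonyl bond C8a–C1, which leaves C1 as a carbamoyl carbon on O2.
2. Both halves come from one ketone 6, made from aldehyde 2 and sparteine-lithiated ethyl carbamate 3 (this sets C3). The two enantiomeric CBS catalysts reduce 6 to the threo alcohol 7 (unit B) and the erythro alcohol 13 (unit A).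
3. Ring order: lactone of unit B first (step 6); then union of 13 with phenol 12 through a temporary trans 1,3-dioxolan-2-iminium ring that is not in the target (double inversion, net retention at C4 of unit A); then lactone of unit A last (step 10); then desilylation.
4. Enabling feature: ring A of 17 is a 4-methoxy-3,5-bis(silyloxy)phenyl ring. Its two free ortho carbons (future C5 and C8a) are homotopic, and each is ortho to one oxygen and para to the other. Because the carbamoyl carbon already sits on O2, closure C8a–C1 can only give the six-membered lactone; the isomeric phthalide cannot form.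
5. The same carbamate carbon directs the lithiation, serves as neighbouring group for the ether, and ends as C1.

Key step: step 10

Assumption: 3,5-dihydroxy-4-methoxybenzaldehyde (1) and ethyl N,N-diisopropylcarbamate (3) are taken as catalogue compounds. TBS = tert-butyldimethylsilyl.

**Route**

Step 1
Reactants: 1 3,5-dihydroxy-4-methoxybenzaldehyde
Product: 2 3,5-bis(TBS-oxy)-4-methoxybenzaldehyde
Conditions: TBSCl, imidazole, DMF, rt
Reagents that add atoms: tert-butyldimethylsilyl chloride (TBSCl), CC(C)(C)[Si](C)(C)Cl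
Why: Silyl ether formation masks both acidic phenols for the organolithium step and keeps the ring electron-rich for the later ring closures; no stereocenter is involved.

Step 2
Reactants: 3 ethyl N,N-diisopropylcarbamate; 2 3,5-bis(TBS-oxy)-4-methoxybenzaldehyde
Product: 5 (2R)-1-[3,5-bis(TBS-oxy)-4-methoxyphenyl]-1-hydroxypropan-2-yl N,N-diisopropylcarbamate (both C1 epimers), via lithiated carbamate sparteine complex 4 (not isolated)
Conditions: s-BuLi, (−)-sparteine, Et2O, −78 °C; then 2, −78 °C; AcOH quench at −78 °C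
Reagents that add atoms: none
Why: Sparteine-mediated asymmetric deprotonation of the O-ethyl carbamate (Hoppe-type lithiation) removes the pro-S proton, and the configurationally stable lithium compound adds to the aldehyde with retention, which sets the future C3 as (R); the carbinol carbon forms without control and is erased in step 3.

Step 3
Reactants: 5 (2R)-1-[3,5-bis(TBS-oxy)-4-methoxyphenyl]-1-hydroxypropan-2-yl N,N-diisopropylcarbamate (both C1 epimers)
Product: 6 (2R)-1-[3,5-bis(TBS-oxy)-4-methoxyphenyl]-1-oxopropan-2-yl N,N-diisopropylcarbamate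
Conditions: Dess–Martin periodinane, CH2Cl2, 0 °C to rt
Reagents that add atoms: none
Why: Dess–Martin oxidation of the secondary benzylic alcohol under near-neutral conditions should converge both epimers to one ketone without epimerising the adjacent carbamate-bearing stereocenter.

Step 4
Reactants: 6 (2R)-1-[3,5-bis(TBS-oxy)-4-methoxyphenyl]-1-oxopropan-2-yl N,N-diisopropylcarbamate
Product: 7 (1R,2R)-1-[3,5-bis(TBS-oxy)-4-methoxyphenyl]-1-hydroxypropan-2-yl N,N-diisopropylcarbamate (threo)
Conditions: (R)-1-methyl-3,3-diphenyltetrahydro-1H,3H-pyrrolo[1,2-c][1,3,2]oxazaborole ((R)-Me-CBS, cat.), BH3·SMe2, THF, −20 °C; then MeOH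
Reagents that add atoms: none
Why: CBS reduction with the aryl group as the large substituent should deliver hydride under catalyst control to give the (1R) carbinol, the future cis C4 of unit B.

Step 5
Reactants: 7 (1R,2R)-1-[3,5-bis(TBS-oxy)-4-methoxyphenyl]-1-hydroxypropan-2-yl N,N-diisopropylcarbamate
Product: 8 (1R,2R)-1-[3,5-bis(TBS-oxy)-4-methoxyphenyl]-1-(TBS-oxy)propan-2-yl N,N-diisopropylcarbamate
Conditions: TBSOTf, 2,6-lutidine, CH2Cl2, 0 °C to rt
Reagents that add atoms: tert-butyldimethylsilyl triflate (TBSOTf), CC(C)(C)[Si](C)(C)OS(=O)(=O)C(F)(F)F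
Why: Silyl ether formation with the reactive triflate caps the hindered benzylic hydroxyl so that Tf2O meets only the carbamate in step 6; no stereocenter changes.

Step 6
Reactants: 8 (1R,2R)-1-[3,5-bis(TBS-oxy)-4-methoxyphenyl]-1-(TBS-oxy)propan-2-yl N,N-diisopropylcarbamate
Product: 11 (3R,4R)-4,6,8-tris(TBS-oxy)-7-methoxy-3-methylisochroman-1-one, via O-triflyl iminium triflate 9 (not isolated), via cyclic iminium ether triflate 10 (not isolated)
Conditions: Tf2O, 2-chloropyridine, CH2Cl2, −78 to 0 °C; then H2O, THF, rt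
Reagents that add atoms: water, O
Why: Proposed new method: this is the O-carbamate variant of the Tf2O-promoted Bischler–Napieralski cyclisation of N-phenethyl carbamates (closest known type, together with Vilsmeier–Haack acylation), tried first on the simpler half. The O-triflyl iminium held on O2 is attacked by either of the two homotopic ortho carbons in a 6-exo-trig Friedel–Crafts closure, and water releases diisopropylamine and the lactone; the hindered C4 silyl ether is a poor internal nucleophile and the cis (3R,4R) centers are untouched.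

Step 7
Reactants: 11 (3R,4R)-4,6,8-tris(TBS-oxy)-7-methoxy-3-methylisochroman-1-one
Product: 12 (3R,4R)-4-(TBS-oxy)-6,8-dihydroxy-7-methoxy-3-methylisochroman-1-one
Conditions: KHF2, MeOH, rt
Reagents that add atoms: none
Why: Bifluoride desilylation is selective for phenolic over alkyl silyl ethers, so both phenols should be freed under non-basic conditions while the C4 silyl ether stays in place.

Step 8
Reactants: 6 (2R)-1-[3,5-bis(TBS-oxy)-4-methoxyphenyl]-1-oxopropan-2-yl N,N-diisopropylcarbamate
Product: 13 (1S,2R)-1-[3,5-bis(TBS-oxy)-4-methoxyphenyl]-1-hydroxypropan-2-yl N,N-diisopropylcarbamate (erythro)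
Conditions: (S)-1-methyl-3,3-diphenyltetrahydro-1H,3H-pyrrolo[1,2-c][1,3,2]oxazaborole ((S)-Me-CBS, cat.), BH3·SMe2, THF, −20 °C; then MeOH
Reagents that add atoms: none
Why: CBS reduction with the enantiomeric catalyst should deliver hydride to the opposite carbonyl face and give the (1S) carbinol, whose configuration is the one needed at C4 of unit A.

Step 9
Reactants: 13 (1S,2R)-1-[3,5-bis(TBS-oxy)-4-methoxyphenyl]-1-hydroxypropan-2-yl N,N-diisopropylcarbamate; 12 (3R,4R)-4-(TBS-oxy)-6,8-dihydroxy-7-methoxy-3-methylisochroman-1-one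
Product: 17 (1S,2R)-1-[3,5-bis(TBS-oxy)-4-methoxyphenyl]-1-{[(3R,4R)-4,8-bis(TBS-oxy)-7-methoxy-3-methyl-1-oxoisochroman-6-yl]oxy}propan-2-yl N,N-diisopropylcarbamate, via benzylic mesylate 14 (not isolated), via dioxolan-2-iminium mesylate 15 (not isolated), via phenol ether 16 (not isolated)
Conditions: Ms2O, iPr2NEt, CH2Cl2, −20 to 0 °C; then 12, iPr2NEt, MeCN, rt to 40 °C; then TBSOTf, 2,6-lutidine, 0 °C
Reagents that add atoms: tert-butyldimethylsilyl triflate (TBSOTf), CC(C)(C)[Si](C)(C)OS(=O)(=O)C(F)(F)F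
Why: Proposed new method: mesylation of the benzylic hydroxyl triggers anchimeric displacement by the carbamate carbonyl oxygen (inversion) to the trans 2-iminio-1,3-dioxolane 15. The more acidic, non-chelated 6-OH phenoxide of 12 should open this temporary ring by SN2 at the benzylic carbon (second inversion), so C4 of unit A ends with net retention as (S). The closest known types are neighbouring-group substitution through 2-amino-1,3-dioxolan-2-ylium ions (opened by halide) and phenoxide opening of benzylic cyclic sulfates; the in-flask silylation of the chelated 8-OH is standard.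

Step 10
Reactants: 17 (1S,2R)-1-[3,5-bis(TBS-oxy)-4-methoxyphenyl]-1-{[(3R,4R)-4,8-bis(TBS-oxy)-7-methoxy-3-methyl-1-oxoisochroman-6-yl]oxy}propan-2-yl N,N-diisopropylcarbamate
Product: 20 (3R,4R)-4,8-bis(TBS-oxy)-6-{[(3R,4S)-6,8-bis(TBS-oxy)-7-methoxy-3-methyl-1-oxoisochroman-4-yl]oxy}-7-methoxy-3-methylisochroman-1-one, via O-triflyl iminium triflate 18 (not isolated), via cyclic iminium ether triflate 19 (not isolated)
Conditions: Tf2O, 2-chloropyridine, CH2Cl2, −78 to 0 °C; then H2O, THF, rt
Reagents that add atoms: water, O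
Why: Proposed new method: Tf2O O-triflylates the carbamate carbonyl of 17 to the O-triflyl iminium 18, a Vilsmeier-type carbon electrophile held on O2; the closest known reaction type is the Tf2O-promoted Bischler–Napieralski cyclisation of N-phenethyl carbamates and amides (and Vilsmeier–Haack acylation), here transposed to an O-carbamate. The ortho carbon of ring A (future C8a), ortho to one silyloxy group and para to the other, attacks the iminium carbon in a 6-exo-trig Friedel–Crafts closure; rearomatisation and loss of triflate give the cyclic iminium ether 19, and water then releases diisopropylamine and the lactone. No stereocenter is formed; C3 and C4 are spectators because no ionisable or acidic position is created next to them. Regioselectivity is secured by symmetry, since the two free ortho carbons of ring A are homotopic, and by the tether, since the carbamoyl carbon on O2 reaches ring A through a six-membered transition state whereas C5 of ring B would need a seven-membered one. Chemoselectivity rests on the preference of Tf2O for carbamate oxygen over lactone, aryl ether and silyl ether oxygen; the benzylic oxygen at C4 is an aryl ether and cannot intercept the iminium irreversibly.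

Step 11
Reactants: 20 (3R,4R)-4,8-bis(TBS-oxy)-6-{[(3R,4S)-6,8-bis(TBS-oxy)-7-methoxy-3-methyl-1-oxoisochroman-4-yl]oxy}-7-methoxy-3-methylisochroman-1-one
Product: 21 (3R,4R)-4,8-dihydroxy-6-{[(3R,4S)-6,8-dihydroxy-7-methoxy-3-methyl-1-oxoisochroman-4-yl]oxy}-7-methoxy-3-methylisochroman-1-one (CNP0139537.4)
Conditions: HF·pyridine, pyridine, THF, 0 °C to rt
Reagents that add atoms: none
Why: Fluoride-mediated desilylation under acidic, non-basic conditions should free the three phenols and the C4 hydroxyl of unit B without base-induced translactonisation to a phthalide and without touching the benzylic aryl ether (no hydrogenolysis is used anywhere).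

**Compound list**

1 | 3,5-dihydroxy-4-methoxybenzaldehyde | COc1c(O)cc(C=O)cc1O | starting material
2 | 3,5-bis(TBS-oxy)-4-methoxybenzaldehyde | COc1c(O[Si](C)(C)C(C)(C)C)cc(C=O)cc1O[Si](C)(C)C(C)(C)C | intermediate
3 | ethyl N,N-diisopropylcarbamate | CCOC(=O)N(C(C)C)C(C)C | starting material
4 | (S)-1-(N,N-diisopropylcarbamoyloxy)ethyllithium, complexed by (−)-sparteine | C[C@H]([Li])OC(=O)N(C(C)C)C(C)C | intermediate
5 | (2R)-1-[3,5-bis(TBS-oxy)-4-methoxyphenyl]-1-hydroxypropan-2-yl N,N-diisopropylcarbamate, both C1 epimers | C[C@@H](OC(=O)N(C(C)C)C(C)C)C(O)c1cc(O[Si](C)(C)C(C)(C)C)c(OC)c(O[Si](C)(C)C(C)(C)C)c1 | intermediate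
6 | (2R)-1-[3,5-bis(TBS-oxy)-4-methoxyphenyl]-1-oxopropan-2-yl N,N-diisopropylcarbamate | C[C@@H](OC(=O)N(C(C)C)C(C)C)C(=O)c1cc(O[Si](C)(C)C(C)(C)C)c(OC)c(O[Si](C)(C)C(C)(C)C)c1 | intermediate
7 | (1R,2R)-1-[3,5-bis(TBS-oxy)-4-methoxyphenyl]-1-hydroxypropan-2-yl N,N-diisopropylcarbamate | C[C@@H](OC(=O)N(C(C)C)C(C)C)[C@H](O)c1cc(O[Si](C)(C)C(C)(C)C)c(OC)c(O[Si](C)(C)C(C)(C)C)c1 | intermediate
8 | (1R,2R)-1-[3,5-bis(TBS-oxy)-4-methoxyphenyl]-1-(TBS-oxy)propan-2-yl N,N-diisopropylcarbamate | C[C@@H](OC(=O)N(C(C)C)C(C)C)[C@H](O[Si](C)(C)C(C)(C)C)c1cc(O[Si](C)(C)C(C)(C)C)c(OC)c(O[Si](C)(C)C(C)(C)C)c1 | intermediate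
9 | O-triflyl iminium triflate of 8 (carbamate oxygen triflylated) | C[C@@H](OC(OS(=O)(=O)C(F)(F)F)=[N+](C(C)C)C(C)C)[C@H](O[Si](C)(C)C(C)(C)C)c1cc(O[Si](C)(C)C(C)(C)C)c(OC)c(O[Si](C)(C)C(C)(C)C)c1.[O-]S(=O)(=O)C(F)(F)F | intermediate
10 | (3R,4R)-1-(diisopropyliminio)-4,6,8-tris(TBS-oxy)-7-methoxy-3-methylisochroman triflate | C[C@H]1OC(=[N+](C(C)C)C(C)C)c2c(O[Si](C)(C)C(C)(C)C)c(OC)c(O[Si](C)(C)C(C)(C)C)cc2[C@H]1O[Si](C)(C)C(C)(C)C.[O-]S(=O)(=O)C(F)(F)F | intermediate
11 | (3R,4R)-4,6,8-tris(TBS-oxy)-7-methoxy-3-methylisochroman-1-one | C[C@H]1OC(=O)c2c(O[Si](C)(C)C(C)(C)C)c(OC)c(O[Si](C)(C)C(C)(C)C)cc2[C@H]1O[Si](C)(C)C(C)(C)C | intermediate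
12 | (3R,4R)-4-(TBS-oxy)-6,8-dihydroxy-7-methoxy-3-methylisochroman-1-one | C[C@H]1OC(=O)c2c(O)c(OC)c(O)cc2[C@H]1O[Si](C)(C)C(C)(C)C | intermediate
13 | (1S,2R)-1-[3,5-bis(TBS-oxy)-4-methoxyphenyl]-1-hydroxypropan-2-yl N,N-diisopropylcarbamate | C[C@@H](OC(=O)N(C(C)C)C(C)C)[C@@H](O)c1cc(O[Si](C)(C)C(C)(C)C)c(OC)c(O[Si](C)(C)C(C)(C)C)c1 | intermediate
14 | (1S,2R)-1-[3,5-bis(TBS-oxy)-4-methoxyphenyl]-1-(methanesulfonyloxy)propan-2-yl N,N-diisopropylcarbamate | C[C@@H](OC(=O)N(C(C)C)C(C)C)[C@@H](OS(C)(=O)=O)c1cc(O[Si](C)(C)C(C)(C)C)c(OC)c(O[Si](C)(C)C(C)(C)C)c1 | intermediate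
15 | (4R,5R)-4-[3,5-bis(TBS-oxy)-4-methoxyphenyl]-2-(diisopropyliminio)-5-methyl-1,3-dioxolane mesylate (trans) | C[C@H]1OC(=[N+](C(C)C)C(C)C)O[C@@H]1c1cc(O[Si](C)(C)C(C)(C)C)c(OC)c(O[Si](C)(C)C(C)(C)C)c1.CS(=O)(=O)[O-] | intermediate
16 | (1S,2R)-1-[3,5-bis(TBS-oxy)-4-methoxyphenyl]-1-{[(3R,4R)-4-(TBS-oxy)-8-hydroxy-7-methoxy-3-methyl-1-oxoisochroman-6-yl]oxy}propan-2-yl N,N-diisopropylcarbamate | C[C@@H](OC(=O)N(C(C)C)C(C)C)[C@@H](Oc1cc2c(c(O)c1OC)C(=O)O[C@H](C)[C@@H]2O[Si](C)(C)C(C)(C)C)c1cc(O[Si](C)(C)C(C)(C)C)c(OC)c(O[Si](C)(C)C(C)(C)C)c1 | intermediate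
17 | (1S,2R)-1-[3,5-bis(TBS-oxy)-4-methoxyphenyl]-1-{[(3R,4R)-4,8-bis(TBS-oxy)-7-methoxy-3-methyl-1-oxoisochroman-6-yl]oxy}propan-2-yl N,N-diisopropylcarbamate | C[C@@H](OC(=O)N(C(C)C)C(C)C)[C@@H](Oc1cc2c(c(O[Si](C)(C)C(C)(C)C)c1OC)C(=O)O[C@H](C)[C@@H]2O[Si](C)(C)C(C)(C)C)c1cc(O[Si](C)(C)C(C)(C)C)c(OC)c(O[Si](C)(C)C(C)(C)C)c1 | intermediate
18 | O-triflyl iminium triflate of 17 (carbamate oxygen triflylated) | C[C@@H](OC(OS(=O)(=O)C(F)(F)F)=[N+](C(C)C)C(C)C)[C@@H](Oc1cc2c(c(O[Si](C)(C)C(C)(C)C)c1OC)C(=O)O[C@H](C)[C@@H]2O[Si](C)(C)C(C)(C)C)c1cc(O[Si](C)(C)C(C)(C)C)c(OC)c(O[Si](C)(C)C(C)(C)C)c1.[O-]S(=O)(=O)C(F)(F)F | intermediate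
19 | cyclic iminium ether triflate: 20 with the C1 carbonyl of unit A replaced by C=N+(iPr)2 | COc1c(O[Si](C)(C)C(C)(C)C)cc2c(c1O[Si](C)(C)C(C)(C)C)C(=[N+](C(C)C)C(C)C)O[C@H](C)[C@H]2Oc1cc2c(c(O[Si](C)(C)C(C)(C)C)c1OC)C(=O)O[C@H](C)[C@@H]2O[Si](C)(C)C(C)(C)C.[O-]S(=O)(=O)C(F)(F)F | intermediate
20 | (3R,4R)-4,8-bis(TBS-oxy)-6-{[(3R,4S)-6,8-bis(TBS-oxy)-7-methoxy-3-methyl-1-oxoisochroman-4-yl]oxy}-7-methoxy-3-methylisochroman-1-one | COc1c(O[Si](C)(C)C(C)(C)C)cc2c(c1O[Si](C)(C)C(C)(C)C)C(=O)O[C@H](C)[C@H]2Oc1cc2c(c(O[Si](C)(C)C(C)(C)C)c1OC)C(=O)O[C@H](C)[C@@H]2O[Si](C)(C)C(C)(C)C | intermediate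
21 | (3R,4R)-4,8-dihydroxy-6-{[(3R,4S)-6,8-dihydroxy-7-methoxy-3-methyl-1-oxoisochroman-4-yl]oxy}-7-methoxy-3-methylisochroman-1-one | COc1c(O)cc2c(c1O)C(=O)O[C@H](C)[C@H]2Oc1cc2c(c(O)c1OC)C(=O)O[C@H](C)[C@@H]2O | target

**Step count and risks**

Total: 11 steps. Longest linear sequence: 10 steps (steps 1 to 7, then 9, 10, 11); step 8 is a one-step branch from ketone 6.

Most likely to fail, riskiest first:

Step 10. The hindered diisopropylcarbamoyl group may activate or cyclise slowly. The activated carbamate may instead leave as a nucleofuge, with ionisation at C3 assisted by the neighbouring aryl ring. Closure onto C5 of ring B may also compete. The fallback reverses the polarity of the same bond formation and uses known chemistry. It sets out from 17: bromination with NBS in MeCN at 0 °C should take place on ring A, which carries no carbonyl and whose two free ortho carbons are equivalent, to give (1S,2R)-1-[2-bromo-3,5-bis(TBS-oxy)-4-methoxyphenyl]-1-{[(3R,4R)-4,8-bis(TBS-oxy)-7-methoxy-3-methyl-1-oxoisochroman-6-yl]oxy}propan-2-yl N,N-diisopropylcarbamate F2. Bromine–lithium exchange with t-BuLi in THF at −100 °C, intramolecular addition of the aryllithium to the carbamate carbonyl (Parham cyclisation, which tolerates esters at this temperature) and an acidic quench at low temperature should expel diisopropylamine from the tetrahedral adduct. The fallback comes back to the route at 20.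

Step 9. Direct displacement of the mesylate by the phenoxide may compete with anchimeric participation and erode the configuration at C4 of unit A. The phenoxide may also add to the iminium carbon, or the mesylate may eliminate to an enol carbamate. The fallback uses a single inversion instead of a double one. It sets out from the epimeric alcohol 7 and phenol 12: a Mitsunobu etherification (PPh3, DIAD, toluene, 0 °C to rt) with the acidic 6-OH of 12 as pronucleophile should invert the benzylic carbon and give 16. Silylation of the chelated 8-OH with TBSOTf and 2,6-lutidine then comes back to the route at 17. Since both epimeric alcohols are at hand from 6, the ether is reachable whichever substitution pathway prevails. This fallback makes no compound outside the list (F0).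

Step 6. The neighbouring C4 silyl ether oxygen may intercept the activated carbamate, giving desilylative closure to a dioxolan-2-iminium ion, or the Friedel–Crafts closure may be slow next to the bulky silyloxy groups. The fallback sets out from 8: NBS in MeCN at 0 °C should brominate one of the two equivalent ortho positions to give (1R,2R)-1-[2-bromo-3,5-bis(TBS-oxy)-4-methoxyphenyl]-1-(TBS-oxy)propan-2-yl N,N-diisopropylcarbamate F1. Parham cyclisation (t-BuLi, THF, −100 °C, then acidic quench at low temperature) comes back to the route at 11.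

**Further compounds**

F2 | step 10 | (1S,2R)-1-[2-bromo-3,5-bis(TBS-oxy)-4-methoxyphenyl]-1-{[(3R,4R)-4,8-bis(TBS-oxy)-7-methoxy-3-methyl-1-oxoisochroman-6-yl]oxy}propan-2-yl N,N-diisopropylcarbamate | C[C@@H](OC(=O)N(C(C)C)C(C)C)[C@@H](Oc1cc2c(c(O[Si](C)(C)C(C)(C)C)c1OC)C(=O)O[C@H](C)[C@@H]2O[Si](C)(C)C(C)(C)C)c1cc(O[Si](C)(C)C(C)(C)C)c(OC)c(O[Si](C)(C)C(C)(C)C)c1Br
F0 | step 9 | none | none
F1 | step 6 | (1R,2R)-1-[2-bromo-3,5-bis(TBS-oxy)-4-methoxyphenyl]-1-(TBS-oxy)propan-2-yl N,N-diisopropylcarbamate | C[C@@H](OC(=O)N(C(C)C)C(C)C)[C@H](O[Si](C)(C)C(C)(C)C)c1cc(O[Si](C)(C)C(C)(C)C)c(OC)c(O[Si](C)(C)C(C)(C)C)c1Br
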